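Late in a run the dissolved gas also attacks the target, so the reading at 15 s is a stage on the way, and I reckon the rate that carries the flask there.

    gas phase ⇌ dissolved gas, rate k1*(csat - [dissolved gas]) (k1 = 0.95 s⁻¹, csat = 0.66 mM)
    target ⇌ isomer of the product (K2 = 0.76, k2 = 0.17 s⁻¹)
    starting material + dissolved gas → target (k3 = 140 M⁻¹ s⁻¹)
    dissolved gas + target → over-reacted product (k4 = 34 M⁻¹ s⁻¹)
    starting material + protic impurity → quenched substrate (k5 = 0.61 M⁻¹ s⁻¹)
    starting material + target → side product (k6 = 0.42 M⁻¹ s⁻¹)

starting material 0.010 M; gas phase 0.66 mM (held); protic impurity 10.0 mM; time 15 s

- in percentages every species weighs as the starting material in it: one side product counts as two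
- at the start none of the gas is dissolved
- run time (flask): 15 s

- green: doubling the saturation concentration of gas phase, all else as stated
- ochre: doubling the transfer coefficient of step 1, all else as stated

* amount of target at 15 s, in percent of the starting material charged
* the change that raises the amount of target at 15 s, in percent of the starting material charged most ("none" if none brings more than 2 percentage points) (green / ochre / none)
* amount of target at 15 s, in percent of the starting material charged, after ochre

The half-life of dissolved gas, by its reaction with starting material alone at the charge, is 0.50 s, much shorter than the run. So I freeze its balance: transfer in equals use. The full transfer rate is 0.627 mM s⁻¹. The starting material takes up gas with a pseudo-first-order constant of 1.40 s⁻¹, faster than the transfer coefficient 0.95 s⁻¹. I call φ the capture share: that constant divided by itself plus the transfer coefficient, the fraction of the full transfer rate that becomes reaction. At the start φ is 0.596, so the flask turns over 0.0374 s⁻¹ of its charge, which unslowed gives 56.1% by the end.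

Suppose 0.5 of the charge remains at the end. Then φ ends at 0.424. The quench takes 6.86%, and the gas reaction, at the mean slowing, takes 48.0%, which leaves 45.1%, close to my supposition.

| Factor | Value |
|---|---|
| end rate against start rate | 0.712 |
| mean slowing | 0.856 |
| target's equilibrium share beside its isomer | 0.568 |
| kept from over-reaction | 0.934 |

Their relaxation half-life, 1.76 s, is short against the run, but target is still being fed, so the equilibrium share from 0.76 is a rough figure, and target may run ahead of it. I commit to 25.4%. Green doubles the start rate, while ochre multiplies it by 1.42, so I choose green. I take ochre's number no further.

The forecast gives 26.2%, 31.5% after ochre, and green, with green higher “despite more over-reaction”.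

The simulation gives 26.3%, 31.9% after ochre, and green, which gains 12 percentage points against 5.6 points for ochre.

With the 48% left in this flask at 15 s, φ ends at 0.415, and the same mean gives 47.6% through the gas reaction, beside 44.9% read as target, isomer, over-reacted product and half the side product. Target holds 0.629 of target plus isomer in this flask, more than the equilibrium share 0.568. The neighbouring flask holds 0.0060 M of starting material, its other charges unchanged. Its φ starts lower, at 0.469, yet its rate per charge starts higher, 0.0490 s⁻¹. With 40.3% left at the end, φ falls to 0.263, and the same reckoning gives 57.4% through the gas reaction. The neighbouring flask reads 53.2% of its own charge on the same count.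

The constants used here are those of an exercise; the result is computed.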